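**Plan**

- Retrosynthesis first cuts the ArCH2–C6 bond of the methylene bridge (alkylation of the free cyclic triketone by an aryl Mannich base). It then cuts, in the dearomatised ring, the bond between the butanoyl-bearing carbon C2 and the oxygenated carbon C1, so that C2 leaves with its acyl group as an acyl carbene (1-diazopentan-2-one) and a cyclopentene-1,3-dione remains.
- The feature used: the six-membered ring is a 2-acyl-1,3-dione, i.e. the butanoyl-bearing carbon lies between two oxygenated ring carbons. The quaternary C4 (Me, prenyl) lies between two ring carbonyls, so it cannot enolise and, being α to a carbonyl, is a poor migrating group.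
- Forward: C-prenylation of 2-methylcyclopentane-1,3-dione, desymmetrising enzymatic reduction, α-hydroxylation, oxidation and enol ether formation give a 4-methoxycyclopent-4-ene-1,3-dione. Addition of the lithiated diazoketone and Rh(II)-induced 1,2-shift enlarge the five-membered ring to the acylated six-membered ring. O-Demethylation and coupling with the aryl Mannich base finish the route.
- Stereochemistry: the single stereocentre is set in step 2, where a ketoreductase distinguishes the enantiotopic carbonyls of the prochiral dione. The carbonyl that survives then fixes the side on which the extra ring oxygen and the inserted carbon are placed; the quaternary carbon is a bystander afterwards.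

Key step: step 8

Assumption: among the ketoreductases that desymmetrise 2,2-disubstituted cyclopentane-1,3-diones, one that gives the hydroxy ketone of the (2R) series is taken to be found by panel screening. The carbinol configuration is immaterial because that carbon is re-oxidised in step 4.

**Route**

Step 1
Reactants: 1 2-methylcyclopentane-1,3-dione; 2 1-bromo-3-methylbut-2-ene (prenyl bromide)
Product: 3 2-methyl-2-(3-methylbut-2-en-1-yl)cyclopentane-1,3-dione
Conditions: NaOH (1 M aq), rt
Reagents that add atoms: none
Why: C-alkylation of the enolate of a cyclic 2-alkyl-1,3-dione with an allylic bromide in water should favour the carbon over the oxygen and gives the prochiral quaternary carbon.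

Step 2
Reactants: 3 2-methyl-2-(3-methylbut-2-en-1-yl)cyclopentane-1,3-dione
Product: 4 (2R,3R)-3-hydroxy-2-methyl-2-(3-methylbut-2-en-1-yl)cyclopentan-1-one
Conditions: ketoreductase (KRED, (2R)-selective, from panel screening), NADP+ (cat.), i-PrOH, phosphate buffer pH 7, 30 °C
Reagents that add atoms: none
Why: enzymatic desymmetrisation (ketoreductase class) should reduce one of the two enantiotopic carbonyls, as is established for 2-alkyl-2-methylcyclopentane-1,3-diones, and the choice of carbonyl by the enzyme sets the quaternary stereocentre.

Step 3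
Reactants: 4 (2R,3R)-3-hydroxy-2-methyl-2-(3-methylbut-2-en-1-yl)cyclopentan-1-one
Product: 5 (2R,3R)-3,5-dihydroxy-2-methyl-2-(3-methylbut-2-en-1-yl)cyclopentan-1-one (both C5 epimers)
Conditions: NaHMDS (2.3 equiv), THF, −78 °C; Davis oxaziridine; AcOH, −78 °C
Reagents that add atoms: 3-phenyl-2-(phenylsulfonyl)oxaziridine, O=S(=O)(c1ccccc1)N1OC1c1ccccc1
Why: the ketone can enolise only towards C5 (C2 is quaternary), so enolate hydroxylation with the Davis reagent should place the oxygen there while the alkoxide is kept cold to suppress retro-aldol opening; the new carbinol centre is lost in step 4.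

Step 4
Reactants: 5 (2R,3R)-3,5-dihydroxy-2-methyl-2-(3-methylbut-2-en-1-yl)cyclopentan-1-one
Product: 6 (R)-4-hydroxy-2-methyl-2-(3-methylbut-2-en-1-yl)cyclopent-4-ene-1,3-dione
Conditions: Dess–Martin periodinane (2.5 equiv), CH2Cl2, 0 °C to rt
Reagents that add atoms: none
Why: Dess–Martin oxidation of both secondary carbinols should give the cyclopentane-1,2,4-trione, which exists as the vinylogous acid 6; the prenyl double bond is not touched and the quaternary centre cannot epimerise.

Step 5
Reactants: 6 (R)-4-hydroxy-2-methyl-2-(3-methylbut-2-en-1-yl)cyclopent-4-ene-1,3-dione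
Product: 7 (R)-4-methoxy-2-methyl-2-(3-methylbut-2-en-1-yl)cyclopent-4-ene-1,3-dione
Conditions: MeOH, TsOH (cat.), 3 Å MS, 40 °C
Reagents that add atoms: methanol, CO
Why: acid-catalysed enol etherification is reversible and should settle on the enol ether in which both carbonyls are conjugated with the double bond, rather than on the isomer with a vicinal dione.

Step 6
Reactants: 8 butanoyl chloride
Product: 9 1-diazopentan-2-one
Conditions: CH2N2 (2.5 equiv, Et2O), 0 °C
Reagents that add atoms: diazomethane, C=[N+]=[N-]
Why: acylation of diazomethane by an acid chloride (first stage of the Arndt–Eistert sequence) gives the α-diazo ketone, with the second equivalent of diazomethane taking up HCl.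

Step 7
Reactants: 7 (R)-4-methoxy-2-methyl-2-(3-methylbut-2-en-1-yl)cyclopent-4-ene-1,3-dione; 9 1-diazopentan-2-one
Product: 11 (4RS,5S)-4-(1-diazo-2-oxopentyl)-4-hydroxy-3-methoxy-5-methyl-5-(3-methylbut-2-en-1-yl)cyclopent-2-en-1-one, via lithiated diazoketone 10 (not isolated)
Conditions: LDA, THF, −78 °C (9 to 10); then 7, −78 °C; AcOH, −78 °C
Reagents that add atoms: none
Why: aldol-type addition of a C-lithiated α-diazo ketone to a ketone should occur at C3 of 7, the carbonyl next to C–OMe, because the other carbonyl is a less electrophilic vinylogous ester and 7 has no enolisable hydrogen; the carbinol centre forms as a mixture that converges in step 8.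

Step 8
Reactants: 11 (4RS,5S)-4-(1-diazo-2-oxopentyl)-4-hydroxy-3-methoxy-5-methyl-5-(3-methylbut-2-en-1-yl)cyclopent-2-en-1-one
Product: 12 (6S)-4-butanoyl-5-hydroxy-3-methoxy-6-methyl-6-(3-methylbut-2-en-1-yl)cyclohexa-2,4-dien-1-one
Conditions: Rh2(OAc)4 (1 mol %), CH2Cl2, 0 °C to rt
Reagents that add atoms: none
Why: Rh2(OAc)4 should turn the diazo group of 11 into a rhodium carbenoid next to the tertiary carbinol, and a 1,2-shift of ring carbon C3 (the sp2 carbon bearing OMe) from the carbinol carbon to the carbenoid carbon, pushed by the hydroxyl lone pair, should give the ring-enlarged 2-acyl-1,3-dione, which enolises to 12. The closest known reaction type is the Rh(II)-catalysed ring expansion of α-diazo-β-hydroxy carbonyl compounds derived from cyclic ketones, a two-stage Tiffeneau–Demjanov-type homologation. No ring is closed: the five-membered ring grows to the six-membered one by insertion of the diazo carbon, with its butanoyl group, between the former C4 and C3. No stereocentre is created; the carbinol centre is lost and the quaternary carbon, which is not part of the migrating bond, keeps its configuration. The step needs migration of the alkenyl carbon and not of the quaternary carbon, and a shift faster than cyclopropanation of the prenyl double bond; the first should hold because alkenyl groups migrate readily to electrophilic carbenoids whereas the quaternary carbon is α to the second ring carbonyl, the second because the hydroxyl-assisted shift takes place at the atom directly next to the carbenoid.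

Step 9
Reactants: 12 (6S)-4-butanoyl-5-hydroxy-3-methoxy-6-methyl-6-(3-methylbut-2-en-1-yl)cyclohexa-2,4-dien-1-one
Product: 13 (4R)-2-butanoyl-3,5-dihydroxy-4-methyl-4-(3-methylbut-2-en-1-yl)cyclohexa-2,5-dien-1-one
Conditions: LiCl (5 equiv), DMF, 110 °C; cold 1 M HCl work-up
Reagents that add atoms: none
Why: the methyl enol ether of a cyclic acyl triketone is a vinylogous methyl ester of a strong carbon acid, so SN2 demethylation by chloride should free the enol without the acid that would cyclise the prenyl group onto a neighbouring enol oxygen.

Step 10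
Reactants: 14 1-(2,4,6-trihydroxyphenyl)butan-1-one
Product: 15 1-(2,6-dihydroxy-4-methoxyphenyl)butan-1-one
Conditions: Me2SO4 (1.0 equiv), K2CO3 (1.0 equiv), acetone, rt
Reagents that add atoms: dimethyl sulfate, COS(=O)(=O)OC
Why: the two ortho hydroxyls are hydrogen-bonded to the acyl carbonyl, so the para hydroxyl is the most acidic and should be methylated selectively with one equivalent of reagent.

Step 11
Reactants: 15 1-(2,6-dihydroxy-4-methoxyphenyl)butan-1-one
Product: 16 1-{3-[(dimethylamino)methyl]-2,4-dihydroxy-6-methoxyphenyl}butan-1-one
Conditions: Eschenmoser's salt (1.0 equiv), i-Pr2NEt (1.1 equiv), CH2Cl2, 0 °C to rt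
Reagents that add atoms: N,N-dimethylmethyleneiminium iodide, C=[N+](C)C.[I-]
Why: Mannich aminomethylation of the electron-rich phenol ortho to a hydroxyl should occur once at either of the two equivalent free ring positions when the iminium salt is the limiting reagent.

Step 12
Reactants: 13 (4R)-2-butanoyl-3,5-dihydroxy-4-methyl-4-(3-methylbut-2-en-1-yl)cyclohexa-2,5-dien-1-one; 16 1-{3-[(dimethylamino)methyl]-2,4-dihydroxy-6-methoxyphenyl}butan-1-one
Product: 18 Elaphopilosin A, via ortho-quinone methide 17 (not isolated)
Conditions: 1,4-dioxane, 90 °C, slow addition of 16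
Reagents that add atoms: none
Why: the acidic triketone protonates the Mannich base, loss of dimethylamine gives the ortho-quinone methide, and Michael addition of the triketone enol through C6, its only unsubstituted ring carbon, should form the methylene bridge (Mannich-base alkylation of a C–H acid) without touching the quaternary stereocentre.

**Compound list**

1 | 2-methylcyclopentane-1,3-dione | CC1C(=O)CCC1=O | starting material
2 | 1-bromo-3-methylbut-2-ene | CC(C)=CCBr | starting material
3 | 2-methyl-2-(3-methylbut-2-en-1-yl)cyclopentane-1,3-dione | CC1(CC=C(C)C)C(=O)CCC1=O | intermediate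
4 | (2R,3R)-3-hydroxy-2-methyl-2-(3-methylbut-2-en-1-yl)cyclopentan-1-one | O=C1[C@](C)(CC=C(C)C)[C@H](O)CC1 | intermediate
5 | (2R,3R)-3,5-dihydroxy-2-methyl-2-(3-methylbut-2-en-1-yl)cyclopentan-1-one (C5 epimers) | O=C1[C@](C)(CC=C(C)C)[C@H](O)CC1O | intermediate
6 | (R)-4-hydroxy-2-methyl-2-(3-methylbut-2-en-1-yl)cyclopent-4-ene-1,3-dione | O=C1[C@](C)(CC=C(C)C)C(=O)C=C1O | intermediate
7 | (R)-4-methoxy-2-methyl-2-(3-methylbut-2-en-1-yl)cyclopent-4-ene-1,3-dione | O=C1[C@](C)(CC=C(C)C)C(=O)C=C1OC | intermediate
8 | butanoyl chloride | CCCC(=O)Cl | starting material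
9 | 1-diazopentan-2-one | CCCC(=O)C=[N+]=[N-] | intermediate
10 | 1-diazo-1-lithiopentan-2-one (not isolated) | CCCC(=O)C([Li])=[N+]=[N-] | intermediate
11 | (4RS,5S)-4-(1-diazo-2-oxopentyl)-4-hydroxy-3-methoxy-5-methyl-5-(3-methylbut-2-en-1-yl)cyclopent-2-en-1-one | OC1(C(=[N+]=[N-])C(=O)CCC)[C@](C)(CC=C(C)C)C(=O)C=C1OC | intermediate
12 | (6S)-4-butanoyl-5-hydroxy-3-methoxy-6-methyl-6-(3-methylbut-2-en-1-yl)cyclohexa-2,4-dien-1-one | CCCC(=O)C1=C(O)[C@](C)(CC=C(C)C)C(=O)C=C1OC | intermediate
13 | (4R)-2-butanoyl-3,5-dihydroxy-4-methyl-4-(3-methylbut-2-en-1-yl)cyclohexa-2,5-dien-1-one | CCCC(=O)C1=C(O)[C@](C)(CC=C(C)C)C(O)=CC1=O | intermediate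
14 | 1-(2,4,6-trihydroxyphenyl)butan-1-one | CCCC(=O)c1c(O)cc(O)cc1O | starting material
15 | 1-(2,6-dihydroxy-4-methoxyphenyl)butan-1-one | CCCC(=O)c1c(O)cc(OC)cc1O | intermediate
16 | 1-{3-[(dimethylamino)methyl]-2,4-dihydroxy-6-methoxyphenyl}butan-1-one | CCCC(=O)c1c(O)cc(OC)c(CN(C)C)c1O | intermediate
17 | 2-butanoyl-3-hydroxy-5-methoxy-6-methylidenecyclohexa-2,4-dien-1-one (not isolated) | C=C1C(OC)=CC(O)=C(C(=O)CCC)C1=O | intermediate
18 | Elaphopilosin A, (4R)-2-butanoyl-6-[(3-butanoyl-2,4-dihydroxy-6-methoxyphenyl)methyl]-3,5-dihydroxy-4-methyl-4-(3-methylbut-2-en-1-yl)cyclohexa-2,5-dien-1-one | CCCC(=O)C1=C(O)[C@](C)(CC=C(C)C)C(O)=C(Cc2c(OC)cc(O)c(C(=O)CCC)c2O)C1=O | target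

**Step count and risks**

Total step count: 12. Longest linear sequence: 9 (steps 1, 2, 3, 4, 5, 7, 8, 9, 12).

Steps most likely to fail:

1. Step 8. The 1,2-shift may take the quaternary carbon instead of the alkenyl carbon, or the carbenoid may be intercepted by the prenyl double bond (intramolecular cyclopropanation). The fallback builds the six-membered ring by condensation instead of insertion and sets out from 6. Its 1,2-dione tautomer would be cleaved between the vicinal carbonyls with Pb(OAc)4 in MeOH/benzene at 0 °C to give dimethyl (R)-2-methyl-2-(3-methylbut-2-en-1-yl)-3-oxopentanedioate F1, in which the stereocentre is untouched. Condensation of F1 with pentan-2-one (NaH in excess, DME, reflux) would acylate the ketone methyl group twice, first at the hindered ester and then by Dieckmann closure onto the second ester; this is the known glutarate-plus-methyl-ketone route to 2-acylcyclohexane-1,3-diones. It comes back to the route at 13.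

2. Step 5. The enol ether may form on the wrong oxygen, giving the isomer with a vicinal dione, or the strained dione may open by methanolysis. The fallback fixes the regiochemistry before the second flanking carbonyl exists and sets out from 5. Selective oxidation of the α-ketol with Cu(OAc)2 in aqueous AcOH/MeOH would give the diosphenol (4R,5R)-2,4-dihydroxy-5-methyl-5-(3-methylbut-2-en-1-yl)cyclopent-2-en-1-one F2, which has a single enol hydroxyl. Methylation (MeI, K2CO3, acetone) would give (4R,5R)-4-hydroxy-2-methoxy-5-methyl-5-(3-methylbut-2-en-1-yl)cyclopent-2-en-1-one F3, and Dess–Martin oxidation of the remaining carbinol returns to the route at 7.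

3. Step 12. The ortho-quinone methide may be captured by enol oxygen, by a second molecule of 16 or by the product, giving ethers, aryl dimers or over-alkylation. The fallback reverses the roles of the partners and sets out from 13. Aminomethylation of 13 at C6 with Eschenmoser's salt would give (4R)-2-butanoyl-6-[(dimethylamino)methyl]-3,5-dihydroxy-4-methyl-4-(3-methylbut-2-en-1-yl)cyclohexa-2,5-dien-1-one F4. Heating F4 with an excess of the phenol 15 (dioxane, 90 °C) would release the exocyclic methylene triketone, which the electron-rich arene attacks in a Friedel–Crafts-type Michael addition; this comes back to the route at 18.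

**Further compounds**

F1 | step 8 | dimethyl (R)-2-methyl-2-(3-methylbut-2-en-1-yl)-3-oxopentanedioate | COC(=O)[C@](C)(CC=C(C)C)C(=O)CC(=O)OC
F2 | step 5 | (4R,5R)-2,4-dihydroxy-5-methyl-5-(3-methylbut-2-en-1-yl)cyclopent-2-en-1-one | O=C1[C@](C)(CC=C(C)C)[C@H](O)C=C1O
F3 | step 5 | (4R,5R)-4-hydroxy-2-methoxy-5-methyl-5-(3-methylbut-2-en-1-yl)cyclopent-2-en-1-one | O=C1[C@](C)(CC=C(C)C)[C@H](O)C=C1OC
F4 | step 12 | (4R)-2-butanoyl-6-[(dimethylamino)methyl]-3,5-dihydroxy-4-methyl-4-(3-methylbut-2-en-1-yl)cyclohexa-2,5-dien-1-one | CCCC(=O)C1=C(O)[C@](C)(CC=C(C)C)C(O)=C(CN(C)C)C1=O
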